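**Plan**
- Cuts (oxane numbering of the target: O1, C2 bearing the acrylic acid, C3, C4, C5 bearing the side chain, C6): the ester C–O (last step); C2′–C3′ of the side chain (sp3–sp2 B-alkyl Suzuki union of oxane 12 with alkenyl iodide 21); C3–C4 of the oxane (radical ring closure); O1–C2 (allylic etherification of vinyloxirane).
- Forward: ether 3 → iodide 4 → the only ring is closed at C3–C4 (5), then C5 is equilibrated (6); vinyl → acetyl → enol triflate → acrylate and ester → vinyl give 12; 21 is built from 6-methylhept-5-en-2-one and pent-4-ynoic acid; Suzuki coupling, then saponification.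
- Enabling feature: C5 carries C1′, which can be held as an ester carbon, so C4=C5 is the alkene of a 2-(alkoxymethyl)acrylate tied through C6–O1 to C2. A radical on C3 then reaches the acrylate CH2 (C4) through a six-membered endo transition state, and the same ester makes C5 epimerisable afterwards.
- Stereochemistry: C2 from a ligand-controlled dynamic kinetic asymmetric etherification of racemic vinyloxirane; C5 by thermodynamic relay from C2 (2,5-trans, both groups equatorial); C7′ by CBS reduction; 3′E by syn-carboalumination, kept in the coupling.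

Key step: step 3

Assumption: in step 1 the (R,R)-ligand is taken to deliver the (S)-ether 3; if the sense of induction is the reverse, the (S,S)-ligand is used and nothing else changes.

Step 1
Reactants: 1 rac-2-ethenyloxirane; 2 methyl 2-(hydroxymethyl)prop-2-enoate
Product: 3 methyl 2-({[(2S)-1-hydroxybut-3-en-2-yl]oxy}methyl)prop-2-enoate
Conditions: Pd2(dba)3·CHCl3 (1 mol%), (1R,2R)-N,N′-bis[2-(diphenylphosphanyl)benzoyl]cyclohexane-1,2-diamine (3 mol%), Et3B (1 mol%), CH2Cl2, rt
Reagents that add atoms: none
Why: Tsuji–Trost-type dynamic kinetic asymmetric etherification: both epoxide enantiomers give π-allyl palladium species that interconvert, and the borate of 2, held by the opened alkoxide, should attack the internal carbon so that the ligand sets the C–O stereocentre as (S).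

Step 2
Reactants: 3 methyl 2-({[(2S)-1-hydroxybut-3-en-2-yl]oxy}methyl)prop-2-enoate
Product: 4 methyl 2-({[(2S)-1-iodobut-3-en-2-yl]oxy}methyl)prop-2-enoate
Conditions: I2, PPh3, imidazole, CH2Cl2, 0 °C to rt (alcohol added last)
Reagents that add atoms: iodine, II
Why: Appel iodination of the primary alcohol (iodide displaces the alkoxyphosphonium group at CH2) should leave the allylic ether stereocentre and both alkenes untouched.

Step 3
Reactants: 4 methyl 2-({[(2S)-1-iodobut-3-en-2-yl]oxy}methyl)prop-2-enoate
Product: 5 methyl (6R)-6-ethenyloxane-3-carboxylate (both C3 epimers)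
Conditions: Bu3SnH (1.2 equiv, syringe pump), Et3B (0.2 equiv)/air, PhMe (0.01 M), rt
Reagents that add atoms: none
Why: Bu3Sn• abstracts iodine from 4, the primary β-alkoxyalkyl radical (which does not lose alkoxide) adds to the CH2 terminus of the 2-(alkoxymethyl)acrylate, and the tertiary α-ester radical takes a hydrogen atom from Bu3SnH (reductive Giese-type cyclisation). The closest known reaction type is the 6-endo cyclisation of 5-(alkoxycarbonyl)hex-5-enyl radicals and of aryl radicals onto 2-(aryloxymethyl)acrylates. The oxane closes in the 6-endo-trig mode by forming C3–C4 of the target (C4–C5 in the locants of 5). The new stereocentre at the ester carbon arises in the hydrogen-atom transfer under weak substrate control only, so an epimer mixture is accepted here and corrected in step 4, while the ether stereocentre from step 1 is not involved. The step needs 6-endo over 5-exo attack and ring closure ahead of direct reduction and of the homoallyl (1,2-vinyl) rearrangement; the ester on the internal alkene carbon makes the CH2 terminus the polarity-matched, unhindered site and speeds the closure, and slow stannane addition at high dilution and room temperature should keep hydrogen transfer and the 3-exo pathway behind.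

Step 4
Reactants: 5 methyl (6R)-6-ethenyloxane-3-carboxylate (both C3 epimers)
Product: 6 methyl (3S,6R)-6-ethenyloxane-3-carboxylate
Conditions: NaOMe (0.3 equiv), MeOH, 50 °C; minor cis ester separated and resubmitted
Reagents that add atoms: none
Why: Base-mediated epimerisation through the ester enolate should enrich the 3,6-trans isomer with ester and vinyl group both equatorial, while the ether stereocentre has no acidic hydrogen and keeps its configuration.

Step 5
Reactants: 6 methyl (3S,6R)-6-ethenyloxane-3-carboxylate
Product: 7 methyl (3S,6R)-6-acetyloxane-3-carboxylate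
Conditions: PdCl2(quinox) (5 mol%; quinox = 2-(4,5-dihydro-1,3-oxazol-2-yl)quinoline), AgSbF6 (12 mol%), aq. TBHP (70%), CH2Cl2, 0 °C to rt
Reagents that add atoms: tert-butyl hydroperoxide, CC(C)(C)OO
Why: Peroxide-mediated Wacker oxidation with the cationic quinoline–oxazoline palladium catalyst should deliver oxygen to the internal carbon of the monosubstituted alkene even next to an ether oxygen, and the α-alkoxy ketone formed is most stable in the existing trans arrangement.

Step 6
Reactants: 7 methyl (3S,6R)-6-acetyloxane-3-carboxylate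
Product: 9 methyl (3S,6R)-6-{1-[(trifluoromethanesulfonyl)oxy]ethenyl}oxane-3-carboxylate, via potassium enolate 8 (not isolated)
Conditions: KHMDS (1.05 equiv), THF, −78 °C; then PhNTf2, −78 to 0 °C
Reagents that add atoms: N-phenylbis(trifluoromethanesulfonimide), O=S(=O)(N(c1ccccc1)S(=O)(=O)C(F)(F)F)C(F)(F)F
Why: Kinetic deprotonation should occur at the methyl group (less hindered than the ring methine, and the ketone is far more acidic than the ester), and O-sulfonylation of the enolate gives the 1,1-disubstituted enol triflate.

Step 7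
Reactants: 9 methyl (3S,6R)-6-{1-[(trifluoromethanesulfonyl)oxy]ethenyl}oxane-3-carboxylate
Product: 10 1-[(2R,5S)-5-formyloxan-2-yl]ethenyl trifluoromethanesulfonate
Conditions: DIBAL-H (1.1 equiv), CH2Cl2, −78 °C; aq. Rochelle salt
Reagents that add atoms: none
Why: Partial reduction of the methyl ester stops at the aluminium hemiacetal at −78 °C, conditions that enol triflates tolerate.

Step 8
Reactants: 10 1-[(2R,5S)-5-formyloxan-2-yl]ethenyl trifluoromethanesulfonate
Product: 11 1-[(2R,5R)-5-ethenyloxan-2-yl]ethenyl trifluoromethanesulfonate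
Conditions: Ph3PCH3Br, KHMDS, THF, −78 to 0 °C
Reagents that add atoms: methyltriphenylphosphonium bromide, C[P+](c1ccccc1)(c1ccccc1)c1ccccc1.[Br-]
Why: Wittig methylenation at low temperature should outrun enolisation of the α-branched aldehyde, so the ring stereocentre is kept (the descriptor changes to R only through the priority change).

Step 9
Reactants: 11 1-[(2R,5R)-5-ethenyloxan-2-yl]ethenyl trifluoromethanesulfonate
Product: 12 methyl 2-[(2R,5R)-5-ethenyloxan-2-yl]prop-2-enoate
Conditions: Pd(OAc)2 (5 mol%), dppp (5 mol%), CO (1 atm), MeOH, Et3N, DMF, 60 °C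
Reagents that add atoms: carbon monoxide, [C-]#[O+]; methanol, CO
Why: Palladium-catalysed alkoxycarbonylation of the enol triflate (oxidative addition, CO insertion, methanolysis) installs the α-substituted acrylate without touching the terminal vinyl group.

Step 10
Reactants: 13 pent-4-ynoic acid
Product: 14 N-methoxy-N-methylpent-4-ynamide
Conditions: MeNHOMe·HCl, EDC·HCl, Et3N, DMAP (cat.), CH2Cl2, 0 °C to rt
Reagents that add atoms: N,O-dimethylhydroxylamine hydrochloride, CNOC.Cl
Why: Carbodiimide amide coupling gives the N-methoxy-N-methylamide needed for a single acylation in step 12.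

Step 11
Reactants: 15 6-methylhept-5-en-2-one
Product: 16 N′-(6-methylhept-5-en-2-ylidene)-2,4,6-tri(propan-2-yl)benzenesulfonohydrazide
Conditions: 2,4,6-tri(propan-2-yl)benzenesulfonohydrazide, MeOH, HCl (cat.), rt
Reagents that add atoms: 2,4,6-tri(propan-2-yl)benzenesulfonohydrazide, CC(C)c1cc(C(C)C)c(S(=O)(=O)NN)c(C(C)C)c1
Why: Acid-catalysed condensation gives the arenesulfonylhydrazone required for the Shapiro reaction.

Step 12
Reactants: 16 N′-(6-methylhept-5-en-2-ylidene)-2,4,6-tri(propan-2-yl)benzenesulfonohydrazide; 14 N-methoxy-N-methylpent-4-ynamide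
Product: 18 10-methyl-6-methylideneundec-9-en-1-yn-5-one, via vinyllithium 17 (not isolated)
Conditions: n-BuLi (2.05 equiv per 16), THF, −78 to 0 °C; then 14 (0.45 equiv), −78 °C to rt; aq. NH4Cl
Reagents that add atoms: none
Why: Shapiro reaction (second deprotonation at the methyl group, loss of sulfinate and N2) gives the 2-lithio-1-alkene; one equivalent is spent on the alkyne C–H and the second acylates the amide, whose chelated tetrahedral adduct prevents over-addition and conjugate addition.

Step 13
Reactants: 18 10-methyl-6-methylideneundec-9-en-1-yn-5-one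
Product: 19 (5R)-10-methyl-6-methylideneundec-9-en-1-yn-5-ol
Conditions: (S)-2-methyl-CBS-oxazaborolidine (20 mol%), catecholborane (1.5 equiv), PhMe, −78 °C; MeOH, then aq. NaOH
Reagents that add atoms: none
Why: Corey–Bakshi–Shibata reduction with the α-branched alkenyl group as the large substituent should give the (R)-carbinol from the (S)-catalyst, and catecholborane at −78 °C does not hydroborate the alkyne or alkenes.

Step 14
Reactants: 19 (5R)-10-methyl-6-methylideneundec-9-en-1-yn-5-ol
Product: 21 (1E,5R)-1-iodo-2,10-dimethyl-6-methylideneundeca-1,9-dien-5-ol, via alkenylalane 20 (not isolated)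
Conditions: AlMe3 (3 equiv), Cp2ZrCl2 (0.3 equiv), CH2Cl2, 0 °C to rt; then I2, THF, −30 to 0 °C
Reagents that add atoms: trimethylaluminium, C[Al](C)C; iodine, II
Why: Zirconium-catalysed carboalumination (Negishi) adds methyl and aluminium syn across the terminal alkyne with aluminium at the terminus, and iodinolysis with retention gives the (E)-iodide; the hydroxyl is masked in the flask as its aluminium alkoxide and the more substituted alkenes do not react.

Step 15
Reactants: 12 methyl 2-[(2R,5R)-5-ethenyloxan-2-yl]prop-2-enoate; 21 (1E,5R)-1-iodo-2,10-dimethyl-6-methylideneundeca-1,9-dien-5-ol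
Product: 23 methyl 2-[(2R,5S)-5-[(3E,7R)-7-hydroxy-4,12-dimethyl-8-methylidenetrideca-3,11-dien-1-yl]oxan-2-yl]prop-2-enoate, via alkylborane 22 (not isolated)
Conditions: 9-BBN (1.2 equiv), THF, rt; then 21, Pd(dppf)Cl2 (5 mol%), AsPh3 (10 mol%), aq. Cs2CO3, DMF, rt
Reagents that add atoms: none
Why: B-alkyl Suzuki–Miyaura coupling: 9-BBN should hydroborate the monosubstituted vinyl group anti-Markovnikov in preference to the electron-poor acrylate, and the sp3–sp2 coupling keeps the alkene geometry and tolerates the free alcohol.

Step 16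
Reactants: 23 methyl 2-[(2R,5S)-5-[(3E,7R)-7-hydroxy-4,12-dimethyl-8-methylidenetrideca-3,11-dien-1-yl]oxan-2-yl]prop-2-enoate
Product: 25 2-[(2R,5S)-5-[(3E,7R)-7-hydroxy-4,12-dimethyl-8-methylidenetrideca-3,11-dien-1-yl]oxan-2-yl]prop-2-enoic acid, via lithium carboxylate 24 (not isolated)
Conditions: LiOH·H2O, THF/MeOH/H2O, rt; then aq. HCl to pH 4, 0 °C
Reagents that add atoms: lithium hydroxide, [Li+].[OH-]
Why: Saponification of the methyl acrylate, which has no α-hydrogen and so cannot lose the ring oxygen by elimination, followed by mild acidification should give the acid without disturbing the allylic alcohol.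

**Compound list**
1 | rac-2-ethenyloxirane | C=CC1CO1 | starting material
2 | methyl 2-(hydroxymethyl)prop-2-enoate | C=C(CO)C(=O)OC | starting material
3 | methyl 2-({[(2S)-1-hydroxybut-3-en-2-yl]oxy}methyl)prop-2-enoate | OC[C@H](C=C)OCC(=C)C(=O)OC | intermediate
4 | methyl 2-({[(2S)-1-iodobut-3-en-2-yl]oxy}methyl)prop-2-enoate | IC[C@H](C=C)OCC(=C)C(=O)OC | intermediate
5 | methyl (6R)-6-ethenyloxane-3-carboxylate (both C3 epimers) | COC(=O)C1CC[C@H](C=C)OC1 | intermediate
6 | methyl (3S,6R)-6-ethenyloxane-3-carboxylate | COC(=O)[C@H]1CC[C@H](C=C)OC1 | intermediate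
7 | methyl (3S,6R)-6-acetyloxane-3-carboxylate | COC(=O)[C@H]1CC[C@H](C(C)=O)OC1 | intermediate
8 | potassium 1-[(2R,5S)-5-(methoxycarbonyl)oxan-2-yl]ethen-1-olate | COC(=O)[C@H]1CC[C@H](C(=C)[O-])OC1.[K+] | intermediate
9 | methyl (3S,6R)-6-{1-[(trifluoromethanesulfonyl)oxy]ethenyl}oxane-3-carboxylate | COC(=O)[C@H]1CC[C@H](C(=C)OS(=O)(=O)C(F)(F)F)OC1 | intermediate
10 | 1-[(2R,5S)-5-formyloxan-2-yl]ethenyl trifluoromethanesulfonate | O=C[C@H]1CC[C@H](C(=C)OS(=O)(=O)C(F)(F)F)OC1 | intermediate
11 | 1-[(2R,5R)-5-ethenyloxan-2-yl]ethenyl trifluoromethanesulfonate | C=C[C@H]1CC[C@H](C(=C)OS(=O)(=O)C(F)(F)F)OC1 | intermediate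
12 | methyl 2-[(2R,5R)-5-ethenyloxan-2-yl]prop-2-enoate | C=C[C@H]1CC[C@H](C(=C)C(=O)OC)OC1 | intermediate
13 | pent-4-ynoic acid | C#CCCC(=O)O | starting material
14 | N-methoxy-N-methylpent-4-ynamide | C#CCCC(=O)N(C)OC | intermediate
15 | 6-methylhept-5-en-2-one | CC(=O)CCC=C(C)C | starting material
16 | N′-(6-methylhept-5-en-2-ylidene)-2,4,6-tri(propan-2-yl)benzenesulfonohydrazide | CC(CCC=C(C)C)=NNS(=O)(=O)c1c(C(C)C)cc(C(C)C)cc1C(C)C | intermediate
17 | (6-methylhepta-1,5-dien-2-yl)lithium | [Li]C(=C)CCC=C(C)C | intermediate
18 | 10-methyl-6-methylideneundec-9-en-1-yn-5-one | C#CCCC(=O)C(=C)CCC=C(C)C | intermediate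
19 | (5R)-10-methyl-6-methylideneundec-9-en-1-yn-5-ol | C#CCC[C@@H](O)C(=C)CCC=C(C)C | intermediate
20 | {(1E,5R)-5-[(dimethylalumanyl)oxy]-2,10-dimethyl-6-methylideneundeca-1,9-dien-1-yl}dimethylalumane | C[Al](C)/C=C(\C)CC[C@@H](O[Al](C)C)C(=C)CCC=C(C)C | intermediate
21 | (1E,5R)-1-iodo-2,10-dimethyl-6-methylideneundeca-1,9-dien-5-ol | I/C=C(\C)CC[C@@H](O)C(=C)CCC=C(C)C | intermediate
22 | methyl 2-[(2R,5S)-5-[2-(9-borabicyclo[3.3.1]nonan-9-yl)ethyl]oxan-2-yl]prop-2-enoate | B1(CC[C@H]3CC[C@H](C(=C)C(=O)OC)OC3)C2CCCC1CCC2 | intermediate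
23 | methyl 2-[(2R,5S)-5-[(3E,7R)-7-hydroxy-4,12-dimethyl-8-methylidenetrideca-3,11-dien-1-yl]oxan-2-yl]prop-2-enoate | C=C(CCC=C(C)C)[C@H](O)CC/C(C)=C/CC[C@H]1CC[C@H](C(=C)C(=O)OC)OC1 | intermediate
24 | lithium 2-[(2R,5S)-5-[(3E,7R)-7-hydroxy-4,12-dimethyl-8-methylidenetrideca-3,11-dien-1-yl]oxan-2-yl]prop-2-enoate | C=C(CCC=C(C)C)[C@H](O)CC/C(C)=C/CC[C@H]1CC[C@H](C(=C)C(=O)[O-])OC1.[Li+] | intermediate
25 | 2-[(2R,5S)-5-[(3E,7R)-7-hydroxy-4,12-dimethyl-8-methylidenetrideca-3,11-dien-1-yl]oxan-2-yl]prop-2-enoic acid | C=C(CCC=C(C)C)[C@H](O)CC/C(C)=C/CC[C@H]1CC[C@H](C(=C)C(=O)O)OC1 | target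

Total step count: 16. Longest linear sequence: 11 steps (steps 1 to 9, then 15 and 16).

**Steps most likely to fail**

Step 4. The equilibration may funnel the mixture only partly, because the conformational preference of an ester next to the ring CH2–O is small, and epimerisation may be slow beside reversible ring opening by loss of the β-alkoxide. The fallback replaces thermodynamic by kinetic discrimination. It sets out from 5: partial saponification (LiOH in deficit, THF/H2O, 0 °C), in which the equatorial trans ester should be hydrolysed faster than the axial cis ester, gives (3S,6R)-6-ethenyloxane-3-carboxylic acid F1, which is extracted into aqueous base away from the unreacted cis-enriched ester. Methylation (TMSCHN2, MeOH/PhMe) returns the route at 6, and the recovered ester is equilibrated again.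

Step 5. The oxidant may be steered to the terminal carbon by the neighbouring ether oxygen (aldehyde formation), or the catalyst may stall through chelation. The fallback replaces the palladium oxidation by a radical Markovnikov hydration followed by alcohol oxidation. It sets out from 6: Mukaiyama hydration (Co(acac)2, PhSiH3, O2, iPrOH, rt) should give methyl (3S,6R)-6-(1-hydroxyethyl)oxane-3-carboxylate F2, whose carbinol configuration is immaterial. Oxidation with Dess–Martin periodinane (CH2Cl2, rt) returns the route at 7.

Step 1. The electron-poor allylic alcohol 2 may bind zerovalent palladium through its alkene and slow turnover, the linear 1,4-adduct or oligomers from the product alcohol may form, and the enantioselectivity may erode. The fallback builds the ether by resolution and Williamson etherification instead. It sets out from 1: hydrolytic kinetic resolution with chiral (salen)Co(OAc) (salen = N,N′-bis(3,5-di-tert-butylsalicylidene)cyclohexane-1,2-diamine dianion, the enantiomer that hydrolyses (S)-1) gives (2S)-but-3-ene-1,2-diol F3. Selective tritylation of the primary hydroxyl (TrCl, Et3N, DMAP) gives (2S)-1-(triphenylmethoxy)but-3-en-2-ol F4. Alkylation of its sodium alkoxide with methyl 2-(bromomethyl)prop-2-enoate (NaH, THF, 0 °C) gives methyl 2-({[(2S)-1-(triphenylmethoxy)but-3-en-2-yl]oxy}methyl)prop-2-enoate F5. Detritylation (TsOH, MeOH, rt) returns the route at 3.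

**Further compounds**
F1 | step 4 | (3S,6R)-6-ethenyloxane-3-carboxylic acid | OC(=O)[C@H]1CC[C@H](C=C)OC1
F2 | step 5 | methyl (3S,6R)-6-(1-hydroxyethyl)oxane-3-carboxylate (both carbinol epimers) | COC(=O)[C@H]1CC[C@H](C(C)O)OC1
F3 | step 1 | (2S)-but-3-ene-1,2-diol | OC[C@@H](O)C=C
F4 | step 1 | (2S)-1-(triphenylmethoxy)but-3-en-2-ol | O[C@H](COC(c1ccccc1)(c1ccccc1)c1ccccc1)C=C
F5 | step 1 | methyl 2-({[(2S)-1-(triphenylmethoxy)but-3-en-2-yl]oxy}methyl)prop-2-enoate | c1ccccc1C(c1ccccc1)(c1ccccc1)OC[C@H](C=C)OCC(=C)C(=O)OC
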